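I began from late times: the candidate steps pass Q on to Z and G, so with D still feeding E each L can end up carrying 3 E. Q is a stage a flask passes through, and what is asked is a moment in that passage.

the same everywhere: D 54 mM (held)

| flask | L | remark | time |
|---|---|---|---|
| midnight | 0.72 M (in portions, 3) | run made earlier; portions every 8.0 h |  |
| alder | 0.30 M (in portions, 3) | the portions of L follow each other after 30 h, the first at the start | 25 h |
| elm | 0.30 M (in portions, 3) | the portions of L follow each other after 5.0 h, the first at the start | 25 h |
| birch | 0.65 M (in portions, 3) | the portions of L follow each other after 8.0 h, the first at the start | 25 h |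
| larch | 0.40 M (in portions, 3) | the portions of L follow each other after 12 h, the first at the start | 25 h |
| cedar | 1.0 M (in portions, 3) | the portions of L follow each other after 25 h, the first at the start | 25 h |

- midnight (time / h: Q / %, L / %): 1.00: 0, 32; 3.00: 6, 28; 5.00: 10, 23; 8.00: 6, 20; 12.0: 13, 44; 15.0: 17, 37

(readings scatter by 1.5 percentage points)

- at the start none of E is dissolved
- candidate steps: L + E -> Q; E + Q -> Z; E + Z <-> G; D <-> E; E -> X
- percentages count the whole charge, also what has not yet gone in

* the flasks put in order of amount of Q, in percent of the L charged, best first, at 25 h (alder / elm / birch / larch / cedar)
* the amount of Q, in percent of the L charged of the flask you put first, at 25 h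
* the amount of Q, in percent of the L charged of the flask you put last, at 25 h

In the midnight run, of the 33.3 % first charged, 20 % read as L and 6 % as Q at 8.00 h, each reading good to 1.5 percentage points. Every L gone past Q had taken at least two E, so the uptake read at least 20.7 % of the charge, and in the midnight run, as read, D fed E at no less than 0.0186 M/h. I took that crossing as the rate-limiting step. But then, if the midnight feed held there, birch needs 34.9 h of feed to carry one portion all the way to G, and I call this estimate the finishing time.

Alder's finishing time is 16.1 h, shorter than 25 h, and its next portion comes only at 30 h, so I expected its Q near zero. Finishing time over interval is higher in birch, at 4.36, than in any other flask, and lower in alder, at 0.537, than in any other, so I put birch first and alder last.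

The forecast gave birch > elm > larch > cedar > alder, with 26.5 % for the first and 6 % for the last, calling alder “one portion, over-reacted”, so we parted on alder's figure.

The flasks came out as birch > elm > larch > cedar > alder, with 21.6 % of Q in birch and 0 % in alder.

    L + E → Q (k = 17.0 /M/h)
    E + Q → Z (k = 33.0 /M/h)
    E + Z ⇌ G (K = 760 /M, k = 27.0 /M/h)
    D ⇌ E, rate k4*(csat - [E]) (kL = 0.430 /h)
    E → X (k = 3.10 × 10⁻⁵ /h)

Birch, whose finishing time of 34.9 h is longer than the 25.0 h, still held 51.9 % as L at that time. Birch with 0.16 M of L has a finishing time of 8.60 h, close to its interval of 8.0 h, and that flask held 74.8 % as G and 4.94 % as Q at 25.0 h.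

(The readings were generated by integration from invented constants.)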